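## Retrosynthetic overview

- Chain first: ω-pentadecalactone 1 already holds the whole C15 tether. One C-methylation through Weinreb amide 2 gives hydroxy ketone 3, and oxidation of its primary alcohol gives keto aldehyde 4.
- Ring (the only one, formed last): the butenolide (O1, C2 carbonyl, C3 methyl-bearing, C4 carboxyl-bearing, C5 stereocentre) is cut at the C4–C5 bond and the lactone C–O bond. This leads back to 4 and achiral itaconic anhydride 5.
- Forward, a chiral amine–squaramide catalyst joins 4 and 5 by aldol addition (adduct 6) and lactonisation to the α-methylene lactone acid 7. This step sets the single stereocentre.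
- The C=C is then moved into the ring in the same pot through mixed anhydrides 8 and 9, and hydrolysis gives isomuronic acid 10.

## Notes before the route

Catalyst Q (leaves no atoms in any product): the 3,5-bis(trifluoromethyl)phenyl squaramide of 9-amino-9-deoxy-epi-quinidine or 9-amino-9-deoxy-epi-quinine.

The pseudoenantiomer of Q used is the one that delivers the dienolate to the si face of 4, which gives the (R) centre; the sense is checked in the first run.

## Route

Step 1
Reactants: 1 ω-pentadecalactone (oxacyclohexadecan-2-one)
Product: 3 16-hydroxyhexadecan-2-one, via Weinreb amide 2 (not isolated)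
Conditions: MeNH(OMe)·HCl (1.5 equiv), i-PrMgCl (3.0 equiv), THF, −15 °C; then MeMgBr (3 equiv), 0 °C to rt; aq. NH4Cl
Reagents that add atoms: MeMgBr (C[Mg]Br); N,O-dimethylhydroxylamine hydrochloride (CNOC.Cl)
Why: Weinreb ketone synthesis in one pot: the chloromagnesium amide made from MeNH(OMe)·HCl and i-PrMgCl opens the lactone to 2, whose magnesium chelate with MeMgBr survives until work-up, so addition stops at the methyl ketone and the amine is released again on quenching; no stereocentre is involved.

Step 2
Reactants: 3 16-hydroxyhexadecan-2-one
Product: 4 15-oxohexadecanal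
Conditions: TEMPO (10 mol %), PhI(OAc)2 (1.1 equiv), CH2Cl2, rt
Reagents that add atoms: none
Why: Oxoammonium-mediated (Piancatelli–Margarita) oxidation takes the primary alcohol to the aldehyde without over-oxidation and leaves the methyl ketone untouched; 4 is used within a day.

Step 3
Reactants: 4 15-oxohexadecanal; 5 itaconic anhydride (3-methylideneoxolane-2,5-dione, 2.0 equiv)
Product: 10 isomuronic acid, via aldol adduct 6 (not isolated), via methylene lactone acid 7 (not isolated), via exo mixed anhydride 8 (not isolated), via endo mixed anhydride 9 (not isolated)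
Conditions: Q (10 mol %, pseudoenantiomer chosen for the (R) product), 4 Å MS, MTBE, 0 °C, 48 h; then Ac2O (1.5 equiv), Et3N (3 equiv), 0 °C to rt, 3 h; then H2O, rt; 1 M HCl work-up; recrystallise
Reagents that add atoms: acetic anhydride (CC(=O)OC(C)=O); water (O)
Why: Proposed new method: the quinuclidine of Q deprotonates 5 at its allylic α-CH2 (the tautomerisation that interconverts itaconic and citraconic anhydride, so citraconic anhydride formed on the side re-enters), the squaramide holds the dienolate while the quinuclidinium N–H activates the aldehyde rather than the much less electrophilic ketone, and C–C bond formation from the ring α-carbon onto the si face of 4 sets the (R)-carbinol centre of 6; the alkoxide then closes onto the distal anhydride carbonyl and releases the carboxylate to give 7 (its carboxyl-bearing centre is irrelevant because it becomes sp2), Ac2O/Et3N converts 7 into 8, whose C–H next to the anhydride carbonyl is as acidic as that of itaconic anhydride, so a 1,3-prototropic shift gives the fully conjugated 9 without touching the oxygen-bearing stereocentre, and water cleaves the acetyl group of 9 again to liberate 10; the closest known reaction type is the cinchona-squaramide-catalysed formal cycloaddition (aldol–lactonisation) of enolisable cyclic anhydrides such as homophthalic and aryl succinic anhydrides with aldehydes, extended here to a vinylogously enolisable alkylidene succinic anhydride and combined with the classical acetic anhydride isomerisation of protolichesterinic-type acids.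

## Compound list

1 | ω-pentadecalactone (oxacyclohexadecan-2-one) | O=C1CCCCCCCCCCCCCCO1 | starting material
2 | 15-hydroxy-N-methoxy-N-methylpentadecanamide (magnesium alkoxide in the flask) | CON(C)C(=O)CCCCCCCCCCCCCCO | intermediate
3 | 16-hydroxyhexadecan-2-one | CC(=O)CCCCCCCCCCCCCCO | intermediate
4 | 15-oxohexadecanal | CC(=O)CCCCCCCCCCCCCC=O | intermediate
5 | itaconic anhydride (3-methylideneoxolane-2,5-dione) | C=C1CC(=O)OC1=O | starting material
6 | 3-[(1R)-1-hydroxy-15-oxohexadecyl]-4-methylideneoxolane-2,5-dione (both epimers at ring C3) | CC(=O)CCCCCCCCCCCCC[C@@H](O)C1C(=O)OC(=O)C1=C | intermediate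
7 | (2R)-4-methylidene-5-oxo-2-(14-oxopentadecyl)oxolane-3-carboxylic acid (both epimers at C3) | CC(=O)CCCCCCCCCCCCC[C@H]1OC(=O)C(=C)C1C(=O)O | intermediate
8 | acetic (2R)-4-methylidene-5-oxo-2-(14-oxopentadecyl)oxolane-3-carboxylic anhydride (both epimers at C3) | CC(=O)CCCCCCCCCCCCC[C@H]1OC(=O)C(=C)C1C(=O)OC(C)=O | intermediate
9 | acetic (2R)-4-methyl-5-oxo-2-(14-oxopentadecyl)-2,5-dihydrofuran-3-carboxylic anhydride | CC(=O)CCCCCCCCCCCCC[C@H]1OC(=O)C(C)=C1C(=O)OC(C)=O | intermediate
10 | isomuronic acid, (2R)-4-methyl-5-oxo-2-(14-oxopentadecyl)-2,5-dihydrofuran-3-carboxylic acid | CC(=O)CCCCCCCCCCCCC[C@H]1OC(=O)C(C)=C1C(=O)O | target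

## Summary and risks

Total step count: 3. Longest linear sequence: 3 steps (1 → 3 → 4 → 10).

Steps most likely to fail, highest risk first:

- **Step 3 (the new reaction).** Risks: attack through the exocyclic γ-carbon of the dienolate instead of the ring α-carbon; modest ee with an unbranched aliphatic aldehyde; self-condensation of 5; some loss of ee during the double-bond shift. The fallback uses known chemistry, sets out from 4 and comes back at 10. Zinc-mediated Barbier allylation–lactonisation of 4 with commercially available dimethyl 2-(bromomethyl)fumarate (Zn dust, THF/sat. aq. NH4Cl, rt, aldehyde-selective) gives racemic methyl 4-methylidene-5-oxo-2-(14-oxopentadecyl)oxolane-3-carboxylate F3. Et3N in CH2Cl2 moves the double bond into the ring, since the ester α-H is acidic enough, to give racemic methyl 4-methyl-5-oxo-2-(14-oxopentadecyl)-2,5-dihydrofuran-3-carboxylate F4. Preparative HPLC on a chiral stationary phase gives methyl (2R)-4-methyl-5-oxo-2-(14-oxopentadecyl)-2,5-dihydrofuran-3-carboxylate F5. 6 M HCl in 1,4-dioxane at 90 °C then cleaves the methyl ester without base and gives 10. This fallback obtains the enantiomer by separation, not by catalysis.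

- **Step 1.** Risks: incomplete aminolysis of the unstrained macrolactone, or some double addition if the chelate breaks down. The fallback sets out from 1 and comes back at 3. Me3SiCH2Li (2.5 equiv, pentane/THF, 0 °C) adds once to give 16-hydroxy-1-(trimethylsilyl)hexadecan-2-one F1. It is held as its lithium enolate and so cannot take up a second carbanion. Methanol then cleaves the C–Si bond and gives 3.

- **Step 2.** Risks: over-oxidation to the acid, or air oxidation and oligomerisation of the long-chain aldehyde during isolation. The fallback sets out from 3 and comes back at 4. Appel iodination (PPh3, I2, imidazole, CH2Cl2) gives 16-iodohexadecan-2-one F2. Amine N-oxide oxidation of the primary iodide (Me3NO, NaHCO3, DMSO, rt) gives 4 with no oxidant that can take the aldehyde further.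

## Further compounds

F1 | step 1 | 16-hydroxy-1-(trimethylsilyl)hexadecan-2-one | C[Si](C)(C)CC(=O)CCCCCCCCCCCCCCO
F2 | step 2 | 16-iodohexadecan-2-one | CC(=O)CCCCCCCCCCCCCCI
F3 | step 3 | methyl 4-methylidene-5-oxo-2-(14-oxopentadecyl)oxolane-3-carboxylate (racemic, cis/trans) | CC(=O)CCCCCCCCCCCCCC1OC(=O)C(=C)C1C(=O)OC
F4 | step 3 | methyl 4-methyl-5-oxo-2-(14-oxopentadecyl)-2,5-dihydrofuran-3-carboxylate (racemic) | CC(=O)CCCCCCCCCCCCCC1OC(=O)C(C)=C1C(=O)OC
F5 | step 3 | methyl (2R)-4-methyl-5-oxo-2-(14-oxopentadecyl)-2,5-dihydrofuran-3-carboxylate | CC(=O)CCCCCCCCCCCCC[C@H]1OC(=O)C(C)=C1C(=O)OC
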